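**Plan**

1. Atom labels follow the daucane skeleton: five-membered ring C1(quaternary, Me)–C2–C3–C4(OH, i-Pr)–C5(H); seven-membered ring C1–C5–C6(O-anisoyl)–C7–C8(Me)=C9–C10. Retrosynthetic cuts, in order: the C6–O acyl bond; the C4–isopropyl bond; C5–H and C6–O (back to a C4(=O)–C5=C6 enone); the C4–C5 bond; the C1–C2 bond; the C8=C9 double bond.
2. Forward: the seven-membered ring arises first by ring-closing metathesis, the quaternary C1 with the C2–C3–C4 chain is added by an auxiliary-controlled Michael addition to acrylonitrile, and the five-membered ring is closed last.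
3. Enabling feature: C4 and C5 are neighbours in the five-membered ring and are linked the other way round through C1–C2–C3. With C5 as the ring ketone and C4 as a nitrile carbon, they form a δ-keto nitrile, so a C5 ketyl can close the ring 5-exo onto C4.
4. C4 comes out of the closure as a ketone (ready for isopropyl addition). The C5 hydroxyl is a helper that is lost with a C6 hydrogen; this makes C5 sp2 again, because a closure that sets C5–H directly on the seven-membered ring is expected to give only the cis-fused bicycle.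
5. Stereochemistry: C1 comes from the (R)-1-phenylethylamine imine. C6–O (epoxidation), C5–H (enolate protonation) and C4–i-Pr (organocerium addition) are each introduced on the face opposite the C1 methyl, giving the trans ring fusion with i-Pr, H5 and O6 cis to one another.
6. Acylation of the secondary C6 hydroxyl ends the route.

Key step: step 5

Remark: in the text C1–C10 are daucane locants (C1 = 8a, C2 = 1, C3 = 2, C4 = 3, C5 = 3a, C6 = 4, C7 = 5, C8 = 6, C9 = 7, C10 = 8 in the azulene names). The facial sense of step 4 is assumed to follow that of 2-methylcycloalkanone imines.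

**Route**

Step 1
Reactants: 1 ethyl 2-methylpent-4-enoate
Product: 2 N-methoxy-N,2-dimethylpent-4-enamide
Conditions: MeNH(OMe)·HCl, i-PrMgCl, THF, −20 °C
Reagents that add atoms: N,O-dimethylhydroxylamine hydrochloride, CNOC.Cl
Why: Weinreb amide formation by aminolysis of the ester with the magnesium amide made in the flask; it stops at the amide, and the racemic α-centre is of no consequence because it is re-formed in step 4.

Step 2
Reactants: 2 N-methoxy-N,2-dimethylpent-4-enamide; 3 4-bromo-2-methylbut-1-ene
Product: 5 2,6-dimethylnona-1,8-dien-5-one, via Grignard reagent 4 (not isolated)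
Conditions: Mg, THF, rt; then 2, 0 °C; aq. NH4Cl
Reagents that add atoms: none
Why: Weinreb ketone synthesis: the N-methoxy-N-methyl amide takes up one equivalent of the Grignard reagent only, so the unsymmetrical dienyl ketone should form without over-addition; no stereocenter is set.

Step 3
Reactants: 5 2,6-dimethylnona-1,8-dien-5-one
Product: 6 2,5-dimethylcyclohept-4-en-1-one
Conditions: second-generation Grubbs catalyst (3 mol %), CH2Cl2 (0.01 M), 40 °C
Reagents that add atoms: none
Why: Ring-closing metathesis between the monosubstituted and the 1,1-disubstituted alkene closes the seven-membered ring and places the trisubstituted C8=C9 double bond with its methyl group; high dilution favours the ring over oligomers.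

Step 4
Reactants: 6 2,5-dimethylcyclohept-4-en-1-one; 7 (R)-1-phenylethylamine; 8 acrylonitrile
Product: 11 3-[(1R)-1,4-dimethyl-7-oxocyclohept-3-en-1-yl]propanenitrile, via imine 9 (not isolated), via cyanoethylated imine 10 (not isolated)
Conditions: 7, p-TsOH (cat.), toluene, reflux (−H2O); 8, THF, 60 °C; 20% aq. AcOH, rt
Reagents that add atoms: water, O
Why: Michael addition of a chiral imine through its more substituted secondary enamine tautomer (aza-ene-type transition state): acrylonitrile is taken up on the enamine face away from the phenyl group of the auxiliary, so both enantiomers of 6 should converge on one quaternary centre, expected to be (R) at C1 with the (R)-amine.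

Step 5
Reactants: 11 3-[(1R)-1,4-dimethyl-7-oxocyclohept-3-en-1-yl]propanenitrile
Product: 13 (3aR,8aR)-3a-hydroxy-6,8a-dimethyl-2,3a,4,5,8,8a-hexahydroazulen-3(1H)-one, via hydroxy ketimine 12 (not isolated)
Conditions: SmI2 (4 equiv), t-BuOH, THF, visible light, rt; then 1 M HCl, rt
Reagents that add atoms: water, O
Why: Single-electron transfer from SmI2 (divalent samarium) to the C5 ketone gives a ketyl that adds to the nitrile carbon C4, held in reach by the C1–C2–C3 tether; the iminyl radical takes a second electron and a proton to give ketimine 12, which is hydrolysed to the C4 ketone on acidic work-up. The closest known reaction type is the reductive ketyl–nitrile coupling of δ-keto nitriles to 2-hydroxycyclopentanones (a pinacol-type cyclization with samarium diiodide or zinc/chlorosilane). The five-membered ring closes in the 5-exo-dig mode onto the ring carbon C5. The one new stereocenter, the C5 carbinol, is fixed by the tether: the new C4–C5 bond must lie on the same face of the seven-membered ring as C2, so the hydroxyl should be cis to the C1 methyl (cis ring fusion). This centre is a helper only and C5 becomes sp2 again in step 6. The step needs chemoselectivity for ketyl formation at the ketone and attack on the nitrile: alkyl nitriles are not reduced by SmI2, and the C8=C9 alkene could be reached only through four-membered or endo transition states.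

Step 6
Reactants: 13 (3aR,8aR)-3a-hydroxy-6,8a-dimethyl-2,3a,4,5,8,8a-hexahydroazulen-3(1H)-one
Product: 14 (8aR)-6,8a-dimethyl-2,5,8,8a-tetrahydroazulen-3(1H)-one
Conditions: Burgess reagent, toluene, 70 °C
Reagents that add atoms: none
Why: Burgess dehydration (syn elimination of the sulfamate ester): the tertiary C5 hydroxyl has β-hydrogens only on C6, so the conjugated C4(=O)–C5=C6 enone is the only alkene that can form, and the helper oxygen on C5 is removed.

Step 7
Reactants: 14 (8aR)-6,8a-dimethyl-2,5,8,8a-tetrahydroazulen-3(1H)-one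
Product: 15 (3aR,4S,8aR)-3a,4-epoxy-6,8a-dimethyl-2,3a,4,5,8,8a-hexahydroazulen-3(1H)-one
Conditions: t-BuOOH, n-BuLi, THF, −78 to −20 °C
Reagents that add atoms: tert-butyl hydroperoxide, CC(C)(C)OO
Why: Weitz–Scheffer-type nucleophilic epoxidation: the peroxide anion attacks only the electron-poor C5=C6 bond (not C8=C9), adding at C6 and closing at C5 on the face opposite the axial C1 methyl on the neighbouring carbon, which should set C6 as (S); the aprotic lithium peroxide is chosen to avoid base-induced migration of the skipped diene.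

Step 8
Reactants: 15 (3aR,4S,8aR)-3a,4-epoxy-6,8a-dimethyl-2,3a,4,5,8,8a-hexahydroazulen-3(1H)-one
Product: 17 (3aS,4S,8aR)-4-hydroxy-6,8a-dimethyl-2,3a,4,5,8,8a-hexahydroazulen-3(1H)-one, via samarium enolate 16 (not isolated)
Conditions: SmI2 (2.5 equiv), THF–MeOH, −90 °C
Reagents that add atoms: none
Why: Reductive opening of the α,β-epoxy ketone by SmI2 cleaves the C5–O bond next to the carbonyl and leaves C6–O untouched; enolate 16 should be protonated at C5 on the face opposite the C1 methyl, the face that also carries the C6 samarium alkoxide able to relay methanol, giving C5–H cis to the C6 oxygen and the trans ring fusion.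

Step 9
Reactants: 17 (3aS,4S,8aR)-4-hydroxy-6,8a-dimethyl-2,3a,4,5,8,8a-hexahydroazulen-3(1H)-one
Product: 18 (3R,3aS,4S,8aR)-6,8a-dimethyl-3-(propan-2-yl)-1,2,3,3a,4,5,8,8a-octahydroazulene-3,4-diol
Conditions: i-PrMgCl, CeCl3, THF, −78 to 0 °C
Reagents that add atoms: isopropylmagnesium chloride, CC(C)[Mg]Cl
Why: 1,2-Addition of an organocerium reagent (low basicity, so enolization, β-elimination and retro-aldol cleavage should be suppressed): the nucleophile should enter the cyclopentanone from the face of H5, because the other face is shielded by C6 on the adjacent carbon and by the C1 methyl in the 1,3-position, giving the C4 carbinol (R) with hydroxyl cis to the methyl.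

Step 10
Reactants: 18 (3R,3aS,4S,8aR)-6,8a-dimethyl-3-(propan-2-yl)-1,2,3,3a,4,5,8,8a-octahydroazulene-3,4-diol; 19 4-methoxybenzoyl chloride
Product: 20 (3R,3aS,4S,8aR)-3-hydroxy-6,8a-dimethyl-3-(propan-2-yl)-1,2,3,3a,4,5,8,8a-octahydroazulen-4-yl 4-methoxybenzoate
Conditions: 19, pyridine, DMAP (cat.), CH2Cl2, 0 °C to rt
Reagents that add atoms: none
Why: Acylation by the acid chloride under nucleophilic catalysis: only the secondary C6 hydroxyl should react, the tertiary C4 hydroxyl being too hindered, and no stereocenter is touched.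

**Compound list**

1 | ethyl 2-methylpent-4-enoate (racemic) | CCOC(=O)C(C)CC=C | starting material
2 | N-methoxy-N,2-dimethylpent-4-enamide (racemic) | CON(C)C(=O)C(C)CC=C | intermediate
3 | 4-bromo-2-methylbut-1-ene | C=C(C)CCBr | starting material
4 | (3-methylbut-3-en-1-yl)magnesium bromide | C=C(C)CC[Mg]Br | intermediate
5 | 2,6-dimethylnona-1,8-dien-5-one (racemic) | C=C(C)CCC(=O)C(C)CC=C | intermediate
6 | 2,5-dimethylcyclohept-4-en-1-one (racemic) | O=C1CCC(C)=CCC1C | intermediate
7 | (R)-1-phenylethylamine | C[C@@H](N)c1ccccc1 | starting material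
8 | acrylonitrile | C=CC#N | starting material
9 | (1R)-N-(2,5-dimethylcyclohept-4-en-1-ylidene)-1-phenylethanamine (both ring C2 epimers) | C[C@@H](N=C1CCC(C)=CCC1C)c1ccccc1 | intermediate
10 | 3-[(1R)-1,4-dimethyl-7-{[(1R)-1-phenylethyl]imino}cyclohept-3-en-1-yl]propanenitrile | C[C@@H](N=C1CCC(C)=CC[C@@]1(C)CCC#N)c1ccccc1 | intermediate
11 | 3-[(1R)-1,4-dimethyl-7-oxocyclohept-3-en-1-yl]propanenitrile | O=C1CCC(C)=CC[C@@]1(C)CCC#N | intermediate
12 | (3aR,8aR)-3-imino-6,8a-dimethyl-2,3,4,5,8,8a-hexahydroazulen-3a(1H)-ol | N=C1CC[C@]2(C)CC=C(C)CC[C@]12O | intermediate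
13 | (3aR,8aR)-3a-hydroxy-6,8a-dimethyl-2,3a,4,5,8,8a-hexahydroazulen-3(1H)-one (hydroxyl cis to the angular methyl) | O=C1CC[C@]2(C)CC=C(C)CC[C@]12O | intermediate
14 | (8aR)-6,8a-dimethyl-2,5,8,8a-tetrahydroazulen-3(1H)-one | O=C1CC[C@]2(C)CC=C(C)CC=C12 | intermediate
15 | (3aR,4S,8aR)-3a,4-epoxy-6,8a-dimethyl-2,3a,4,5,8,8a-hexahydroazulen-3(1H)-one (epoxide trans to the angular methyl) | O=C1CC[C@]2(C)CC=C(C)C[C@@H]3O[C@]123 | intermediate
16 | disamarium tetraiodide salt of (4S,8aR)-6,8a-dimethyl-4-oxido-1,2,4,5,8,8a-hexahydroazulen-3-olate (enolate at C3=C3a, alkoxide at C4) | [O-]C1=C2[C@@H]([O-])CC(C)=CC[C@@]2(C)CC1.[Sm+3].[Sm+3].[I-].[I-].[I-].[I-] | intermediate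
17 | (3aS,4S,8aR)-4-hydroxy-6,8a-dimethyl-2,3a,4,5,8,8a-hexahydroazulen-3(1H)-one (trans-fused) | O=C1CC[C@]2(C)CC=C(C)C[C@H](O)[C@@H]12 | intermediate
18 | (3R,3aS,4S,8aR)-6,8a-dimethyl-3-(propan-2-yl)-1,2,3,3a,4,5,8,8a-octahydroazulene-3,4-diol | O[C@H]1CC(C)=CC[C@@]2(C)CC[C@@](O)(C(C)C)[C@H]12 | intermediate
19 | 4-methoxybenzoyl chloride | COc1ccc(C(=O)Cl)cc1 | starting material
20 | (3R,3aS,4S,8aR)-3-hydroxy-6,8a-dimethyl-3-(propan-2-yl)-1,2,3,3a,4,5,8,8a-octahydroazulen-4-yl 4-methoxybenzoate | COc1ccc(C(=O)O[C@H]2CC(C)=CC[C@@]3(C)CC[C@@](O)(C(C)C)[C@H]23)cc1 | target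

**Step count and risks**

Total step count: 10. Longest linear sequence: 10 steps (from 1).

Steps most likely to fail:

1. Step 8. The enolate may be protonated on the wrong face (cis ring fusion), or the C6 alkoxide may be lost by β-elimination back to the enone. Fallback from 14, returning at 18; it sets C5–H by hydrogen-atom transfer to a radical instead of enolate protonation. i-PrMgCl/CeCl3 should add to the enone carbonyl of 14 to give (3R,8aR)-6,8a-dimethyl-3-(propan-2-yl)-1,2,3,5,8,8a-hexahydroazulen-3-ol F5, with the hydroxyl expected cis to the C1 methyl. VO(acac)2 with t-BuOOH should then epoxidize C5=C6 on the face of that hydroxyl to give (3R,3aS,4R,8aR)-3a,4-epoxy-6,8a-dimethyl-3-(propan-2-yl)-1,2,3,3a,4,5,8,8a-octahydroazulen-3-ol F6. Trivalent titanium made from (C5H5)2TiCl2 and Zn, with 1,4-cyclohexadiene, should open the epoxide homolytically at C5; the tertiary radical should take up hydrogen on the face opposite the C1 methyl and the two oxygens, giving (3R,3aS,4R,8aR)-6,8a-dimethyl-3-(propan-2-yl)-1,2,3,3a,4,5,8,8a-octahydroazulene-3,4-diol F7. Dess–Martin periodinane should oxidize C6 to (3R,3aR,8aR)-3-hydroxy-6,8a-dimethyl-3-(propan-2-yl)-2,3,3a,5,8,8a-hexahydroazulen-4(1H)-one F8. An Evans–Saksena reduction with Me4NBH(OAc)3, hydride delivered from the C4 hydroxyl, should then give 18.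

2. Step 7. The peroxide may add with poor facial selectivity, or the base may move the skipped diene into conjugation. Fallback from 14, returning at 17. Copper-catalysed conjugate borylation (CuCl, NaOt-Bu, bis(pinacolato)diboron, MeOH, THF) should give (3aR,4S,8aR)-6,8a-dimethyl-4-(4,4,5,5-tetramethyl-1,3,2-dioxaborolan-2-yl)-2,3a,4,5,8,8a-hexahydroazulen-3(1H)-one F4. Oxidation of the C–B bond with NaBO3·4H2O, with retention, should give 17.

3. Step 5. The ketyl may be reduced further to the secondary alcohol, or may dimerize, faster than it attacks the nitrile next to the quaternary carbon. Fallback from 11, returning at 14. KN(SiMe3)2 and PhNTf2 should convert the ketone into the dienyl triflate 3-[(1R)-1,5-dimethyl-2-(trifluoromethanesulfonyloxy)cyclohepta-2,5-dien-1-yl]propanenitrile F1. i-Bu2AlH at −78 °C followed by hydrolysis should give the aldehyde 3-[(1R)-1,5-dimethyl-2-(trifluoromethanesulfonyloxy)cyclohepta-2,5-dien-1-yl]propanal F2. An intramolecular Nozaki–Hiyama–Kishi reaction (CrCl2, NiCl2 cat., DMF) should close the same C4–C5 bond from the alkenyl carbon to give (8aR)-6,8a-dimethyl-1,2,3,5,8,8a-hexahydroazulen-3-ol F3, and Dess–Martin periodinane should oxidize it to 14.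

Further compounds
F1 | step 5 | 3-[(1R)-1,5-dimethyl-2-(trifluoromethanesulfonyloxy)cyclohepta-2,5-dien-1-yl]propanenitrile | N#CCC[C@]1(C)CC=C(C)CC=C1OS(=O)(=O)C(F)(F)F
F2 | step 5 | 3-[(1R)-1,5-dimethyl-2-(trifluoromethanesulfonyloxy)cyclohepta-2,5-dien-1-yl]propanal | O=CCC[C@]1(C)CC=C(C)CC=C1OS(=O)(=O)C(F)(F)F
F3 | step 5 | (8aR)-6,8a-dimethyl-1,2,3,5,8,8a-hexahydroazulen-3-ol (both C3 epimers) | OC1CC[C@]2(C)CC=C(C)CC=C12
F4 | step 7 | (3aR,4S,8aR)-6,8a-dimethyl-4-(4,4,5,5-tetramethyl-1,3,2-dioxaborolan-2-yl)-2,3a,4,5,8,8a-hexahydroazulen-3(1H)-one | O=C1CC[C@]2(C)CC=C(C)C[C@H](B3OC(C)(C)C(C)(C)O3)[C@@H]12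
F5 | step 8 | (3R,8aR)-6,8a-dimethyl-3-(propan-2-yl)-1,2,3,5,8,8a-hexahydroazulen-3-ol | CC(C)[C@]1(O)CC[C@]2(C)CC=C(C)CC=C12
F6 | step 8 | (3R,3aS,4R,8aR)-3a,4-epoxy-6,8a-dimethyl-3-(propan-2-yl)-1,2,3,3a,4,5,8,8a-octahydroazulen-3-ol | CC(C)[C@]1(O)CC[C@]2(C)CC=C(C)C[C@H]3O[C@@]123
F7 | step 8 | (3R,3aS,4R,8aR)-6,8a-dimethyl-3-(propan-2-yl)-1,2,3,3a,4,5,8,8a-octahydroazulene-3,4-diol | O[C@@H]1CC(C)=CC[C@@]2(C)CC[C@@](O)(C(C)C)[C@H]12
F8 | step 8 | (3R,3aR,8aR)-3-hydroxy-6,8a-dimethyl-3-(propan-2-yl)-2,3,3a,5,8,8a-hexahydroazulen-4(1H)-one | O=C1CC(C)=CC[C@@]2(C)CC[C@@](O)(C(C)C)[C@H]12
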